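**Plan** (germacrane numbering: ring C1–C10, lactone carbons C11–C13, C14 on C10, C15 on C4)

1. Retrosynthesis: the 1,10-epoxide is removed first (late peracid epoxidation of the E-1(10) olefin). The butenolide is then cut at O–C6 and C7=C11, together with the C13–OAc bond, into a ten-membered 6-mesyloxy-7-ketone, 2-(diethoxyphosphoryl)acrylic acid and acetate, which are united in one flask.
2. Enabling feature: C6 is both α to C7 (a ketone in the precursor) and allylic to C4=C5, so it accepts a carboxylate by SN2 with inversion. The five-membered ring O–C6–C7=C11–C12 is then an intramolecular Horner–Wadsworth–Emmons (HWE) retron, and the CH2OAc on C11 is the retron of acetate addition to a 2-phosphonoacrylate.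
3. The carbocycle is cut at C8–C9 (C-alkylation of an allyl β-keto ester by the C9 allylic chloride; the allyl ester is a helper removed by decarboxylation). The chain is cut at C7–C8 (acetate aldol), C2–C3 (vinylogous Mukaiyama aldol) and C4=C5 (Wittig).
4. Forward order: C5–C7 chiron → C3–C7 enal → C9–C7 chain → C8 added → ten-membered ring → butenolide → epoxide.
5. Stereochemistry: C6 comes from (R)-glyceraldehyde acetonide, is carried as 6S and inverted to 6R in the key step. C3 is set by a catalyst-controlled vinylogous aldol, both E-olefins by the Wittig and aldol steps, and C1/C10 by peracid attack on the exposed face of the germacranolide.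

Key step: step 18

Remark: the target is read as (1R,3S,6R,10R),4E; from the ring closure (step 12) onward all operations are kept at or below 40 °C, because 1(10),4-germacradienes undergo Cope rearrangement on heating.

**Route**

Step 1
Reactants: 1 (R)-2,2-dimethyl-1,3-dioxolane-4-carbaldehyde; 2 2-(triphenyl-λ5-phosphanylidene)propanal
Product: 3 (S,E)-3-(2,2-dimethyl-1,3-dioxolan-4-yl)-2-methylprop-2-enal
Conditions: toluene, 60 °C
Reagents that add atoms: none
Why: Wittig olefination with a formyl-stabilised ylide should give the trisubstituted E-enal (C4=C5) while the C6 stereocentre of 1 is carried over untouched.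

Step 2
Reactants: 4 methyl (E)-2-methylbut-2-enoate (methyl tiglate)
Product: 5 tert-butyl[(1-methoxy-2-methylbuta-1,3-dien-1-yl)oxy]dimethylsilane
Conditions: LiN(i-Pr)2, DMPU, THF, −78 °C; then t-BuMe2SiCl, −78 °C → rt
Reagents that add atoms: tert-butyldimethylsilyl chloride, CC(C)(C)[Si](C)(C)Cl
Why: γ-deprotonation of the enoate and O-silylation of the extended enolate is the standard preparation of a vinylogous silyl ketene acetal.

Step 3
Reactants: 3 (S,E)-3-(2,2-dimethyl-1,3-dioxolan-4-yl)-2-methylprop-2-enal; 5 tert-butyl[(1-methoxy-2-methylbuta-1,3-dien-1-yl)oxy]dimethylsilane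
Product: 6 methyl (2E,5S,6E)-7-[(4S)-2,2-dimethyl-1,3-dioxolan-4-yl]-5-hydroxy-2,6-dimethylhepta-2,6-dienoate
Conditions: SiCl4 (1.1 equiv), (S,S)-binaphthyldiamine-derived bisphosphoramide (5 mol %, the antipode that directs Si-face attack), i-Pr2NEt (10 mol %), CH2Cl2, −78 °C; aq. NaHCO3 work-up
Reagents that add atoms: none
Why: in this catalytic enantioselective vinylogous Mukaiyama aldol addition the dienolate should attack through its γ-carbon on the Si face of the enal fixed by the chiral Lewis-base-bound silicon cation, which sets C3 as S under catalyst control and forms the new C1=C10 enoate as the E isomer.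

Step 4
Reactants: 6 methyl (2E,5S,6E)-7-[(4S)-2,2-dimethyl-1,3-dioxolan-4-yl]-5-hydroxy-2,6-dimethylhepta-2,6-dienoate
Product: 7 (2E,5S,6E)-7-[(4S)-2,2-dimethyl-1,3-dioxolan-4-yl]-2,6-dimethylhepta-2,6-diene-1,5-diol
Conditions: i-Bu2AlH (3.5 equiv), CH2Cl2, −78 → 0 °C; aq. potassium sodium tartrate
Reagents that add atoms: none
Why: 1,2-reduction of the conjugated ester by i-Bu2AlH should give the primary allylic alcohol without touching the acetonide.

Step 5
Reactants: 7 (2E,5S,6E)-7-[(4S)-2,2-dimethyl-1,3-dioxolan-4-yl]-2,6-dimethylhepta-2,6-diene-1,5-diol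
Product: 8 (1E,3S,5E)-7-chloro-1-[(4S)-2,2-dimethyl-1,3-dioxolan-4-yl]-2,6-dimethylhepta-1,5-dien-3-ol
Conditions: NCS, Me2S, CH2Cl2, −30 → 0 °C
Reagents that add atoms: N-chlorosuccinimide, ClN1C(=O)CCC1=O
Why: Corey–Kim chlorination should convert the less hindered primary allylic alcohol into the chloride by SN2 on the alkoxysulfonium salt without allylic transposition, the secondary C3 alcohol reacting more slowly.

Step 6
Reactants: 8 (1E,3S,5E)-7-chloro-1-[(4S)-2,2-dimethyl-1,3-dioxolan-4-yl]-2,6-dimethylhepta-1,5-dien-3-ol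
Product: 9 (1E,3S,5E)-7-chloro-1-[(4S)-2,2-dimethyl-1,3-dioxolan-4-yl]-2,6-dimethylhepta-1,5-dien-3-yl acetate
Conditions: Ac2O, pyridine, DMAP (cat.), CH2Cl2, 0 °C
Reagents that add atoms: acetic anhydride, CC(=O)OC(C)=O
Why: DMAP-catalysed acylation installs the C3 acetate of the target, which then serves as its own protecting group.

Step 7
Reactants: 9 (1E,3S,5E)-7-chloro-1-[(4S)-2,2-dimethyl-1,3-dioxolan-4-yl]-2,6-dimethylhepta-1,5-dien-3-yl acetate
Product: 10 (2S,3E,5S,7E)-9-chloro-1,2-dihydroxy-4,8-dimethylnona-3,7-dien-5-yl acetate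
Conditions: AcOH/H2O/THF (3:1:1), 35 °C
Reagents that add atoms: none
Why: mild acid hydrolysis of the terminal acetonide should free the C6/C7 diol while the acetate and the primary allylic chloride survive.

Step 8
Reactants: 10 (2S,3E,5S,7E)-9-chloro-1,2-dihydroxy-4,8-dimethylnona-3,7-dien-5-yl acetate
Product: 11 (2S,3E,5S,7E)-9-chloro-4,8-dimethyl-1,2-bis(triethylsilyloxy)nona-3,7-dien-5-yl acetate
Conditions: Et3SiOTf (2.5 equiv), 2,6-lutidine, CH2Cl2, −78 °C
Reagents that add atoms: triethylsilyl trifluoromethanesulfonate, CC[Si](CC)(CC)OS(=O)(=O)C(F)(F)F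
Why: a silyl triflate with a hindered base silylates both hydroxyls at low temperature without N-alkylation of the base by the allylic chloride.

Step 9
Reactants: 11 (2S,3E,5S,7E)-9-chloro-4,8-dimethyl-1,2-bis(triethylsilyloxy)nona-3,7-dien-5-yl acetate
Product: 12 (2S,3E,5S,7E)-9-chloro-4,8-dimethyl-1-oxo-2-(triethylsilyloxy)nona-3,7-dien-5-yl acetate
Conditions: (COCl)2 (4 equiv), DMSO (8 equiv), CH2Cl2, −78 → −40 °C; then Et3N, −78 → 0 °C
Reagents that add atoms: none
Why: under Swern conditions a primary triethylsilyl ether is cleaved by the chlorosulfonium salt and oxidised directly to the aldehyde while the secondary silyl ether stays, a known selective unmasking-oxidation that avoids a separate deprotection.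

Step 10
Reactants: 12 (2S,3E,5S,7E)-9-chloro-4,8-dimethyl-1-oxo-2-(triethylsilyloxy)nona-3,7-dien-5-yl acetate; 13 allyl acetate
Product: 14 allyl (4S,5E,7S,9E)-7-acetoxy-11-chloro-3-hydroxy-6,10-dimethyl-4-(triethylsilyloxy)undeca-5,9-dienoate (both C3 epimers)
Conditions: LiN(i-Pr)2, 13, THF, −78 °C; then 12, −78 °C; AcOH quench
Reagents that add atoms: none
Why: aldol addition of the lithium ester enolate to the aldehyde at −78 °C forms the C7–C8 bond faster than enolisation at C6 or attack on the acetate and the chloride, and the new carbinol configuration is irrelevant because it is oxidised next.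

Step 11
Reactants: 14 allyl (4S,5E,7S,9E)-7-acetoxy-11-chloro-3-hydroxy-6,10-dimethyl-4-(triethylsilyloxy)undeca-5,9-dienoate
Product: 15 allyl (4S,5E,7S,9E)-7-acetoxy-11-chloro-6,10-dimethyl-3-oxo-4-(triethylsilyloxy)undeca-5,9-dienoate
Conditions: Dess–Martin periodinane, pyridine, CH2Cl2, 0 °C → rt
Reagents that add atoms: none
Why: Dess–Martin oxidation of the β-hydroxy ester gives the β-keto ester under buffered conditions that should not epimerise C6.

Step 12
Reactants: 15 allyl (4S,5E,7S,9E)-7-acetoxy-11-chloro-6,10-dimethyl-3-oxo-4-(triethylsilyloxy)undeca-5,9-dienoate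
Product: 16 allyl (3S,4E,6S,8E)-6-acetoxy-5,9-dimethyl-2-oxo-3-(triethylsilyloxy)cyclodeca-4,8-diene-1-carboxylate (both C1 epimers)
Conditions: Cs2CO3 (3 equiv), NaI (0.1 equiv), DMF, 2 mM by slow addition, 40 °C
Reagents that add atoms: none
Why: intramolecular SN2 C-alkylation of the caesium β-keto ester enolate by the primary allylic chloride closes the ten-membered (E,E)-1(10),4-diene ring (C8–C9), the classical carbanion–allylic halide closure of germacranes, and because only the doubly activated C8–H is deprotonated C6 is not epimerised.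

Step 13
Reactants: 16 allyl (3S,4E,6S,8E)-6-acetoxy-5,9-dimethyl-2-oxo-3-(triethylsilyloxy)cyclodeca-4,8-diene-1-carboxylate
Product: 18 (2S,3E,5S,7E)-5-acetoxy-4,8-dimethyl-2-(triethylsilyloxy)cyclodeca-3,7-dien-1-one, via β-keto acid 17 (not isolated)
Conditions: Pd(PPh3)4 (5 mol %), morpholine (2 equiv), THF, 0 °C → rt
Reagents that add atoms: none
Why: zerovalent palladium ionises the unhindered allyl ester far faster than the hindered ring C3 acetate, morpholine traps the allyl group (Tsuji–Trost deallylation), and the β-keto acid loses CO2 at room temperature to remove the activating group.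

Step 14
Reactants: 18 (2S,3E,5S,7E)-5-acetoxy-4,8-dimethyl-2-(triethylsilyloxy)cyclodeca-3,7-dien-1-one
Product: 19 (2S,3E,5S,7E)-5-acetoxy-2-hydroxy-4,8-dimethylcyclodeca-3,7-dien-1-one
Conditions: HF·pyridine, pyridine, THF, 0 °C
Reagents that add atoms: none
Why: buffered fluoride cleaves the secondary triethylsilyl ether without the acid or base that would trigger ketol isomerisation or transannular reactions.

Step 15
Reactants: 19 (2S,3E,5S,7E)-5-acetoxy-2-hydroxy-4,8-dimethylcyclodeca-3,7-dien-1-one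
Product: 20 (2S,3E,5S,7E)-5-acetoxy-4,8-dimethyl-2-(methylsulfonyloxy)cyclodeca-3,7-dien-1-one
Conditions: Ms2O, pyridine, CH2Cl2, −20 → 0 °C
Reagents that add atoms: methanesulfonic anhydride, CS(=O)(=O)OS(C)(=O)=O
Why: O-sulfonylation of the α-ketol with a weak base gives the α-mesyloxy ketone with retention at C6, and the adjacent carbonyl suppresses ionisation of the allylic sulfonate.

Step 16
Reactants: 21 tert-butyl 2-(diethoxyphosphoryl)acetate
Product: 24 tert-butyl 2-(diethoxyphosphoryl)prop-2-enoate, via Mannich base 22 (not isolated), via trimethylammonium iodide 23 (not isolated)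
Conditions: NaH, THF, 0 °C; Me2N=CH2+ I−, 0 °C → rt; then MeI, rt; then aq. NaHCO3
Reagents that add atoms: dimethyl(methylene)ammonium iodide, C=[N+](C)C.[I-]
Why: Mannich reaction of the phosphonoacetate anion with the preformed iminium salt, N-methylation and E1cB loss of trimethylamine is the standard α-methylenation of an active methylene compound and tolerates the tert-butyl ester.

Step 17
Reactants: 24 tert-butyl 2-(diethoxyphosphoryl)prop-2-enoate
Product: 25 2-(diethoxyphosphoryl)prop-2-enoic acid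
Conditions: CF3CO2H/CH2Cl2 (1:4), 0 °C → rt
Reagents that add atoms: none
Why: acidolysis of the tert-butyl ester with loss of isobutene leaves the diethyl phosphonate and the acrylate untouched.

Step 18
Reactants: 20 (2S,3E,5S,7E)-5-acetoxy-4,8-dimethyl-2-(methylsulfonyloxy)cyclodeca-3,7-dien-1-one; 25 2-(diethoxyphosphoryl)prop-2-enoic acid; 26 caesium acetate
Product: 29 (3S,6R)-3,13-diacetoxygermacra-1(10)E,4E,7(11)-trien-12,6-olide, via phosphonoacrylate ester 27 (not isolated), via acetate adduct carbanion 28 (not isolated)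
Conditions: 25 (1.1 equiv), Cs2CO3 (0.55 equiv), DMF, 0 °C; add 20, 0 °C → rt; then 26 (5 equiv), 18-crown-6 (0.2 equiv), rt → 40 °C, one flask
Reagents that add atoms: none
Why: Proposed new method: the caesium carboxylate of 25 displaces the C6 mesylate of 20 by SN2, accelerated by the flanking C7 carbonyl (O–C6 bond, inversion); acetate then adds reversibly to the doubly activated 2-phosphonoacrylate of 27, and the phosphonate carbanion 28 is captured by the C7 ketone in an intramolecular HWE olefination that expels diethyl phosphate irreversibly (C11=C7 bond). The closest known reaction types are carboxylate displacement of α-sulfonyloxy ketones followed by intramolecular HWE butenolide formation, and the tandem conjugate addition–HWE of alkoxides or thiolates with 2-phosphonoacrylates; only the carboxylate as Michael donor is new, and it is argued from the fact that E1cB loss of acetate from 28 merely returns 27, so the olefination drains the equilibrium. The butenolide closes by 5-exo-trig attack of the C11 carbanion on the C7 carbonyl within the ester tether. C6 is the only stereocentre formed, and its R configuration follows from backside displacement of the (S)-mesylate, which has no sp3 β-hydrogen for elimination. The step needs SN2 over SN2′ attack, which the fully substituted C4 terminus and the α-keto activation of C6 secure, and it needs acetate to reach C13 and not C6, which is secured by adding it only after the mesylate is consumed. Acetate is too weak a base to epimerise the γ-hydrogen at C6 of the product or to cleave the C3 acetate.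

Step 19
Reactants: 29 (3S,6R)-3,13-diacetoxygermacra-1(10)E,4E,7(11)-trien-12,6-olide
Product: 30 (1R,3S,6R,10R)-3,13-diacetoxy-1,10-epoxygermacra-4E,7(11)-dien-12,6-olide
Conditions: mCPBA (1.1 equiv), Na2HPO4, CH2Cl2, 0 °C
Reagents that add atoms: meta-chloroperoxybenzoic acid, OOC(=O)c1cccc(Cl)c1
Why: in this Prilezhaev epoxidation the electron-rich 1(10) E-olefin should react before the C4=C5 olefin (deactivated by two allylic oxygens) and the butenolide, and the peracid is expected to attack its exposed outer face in the crown conformer with C14 and C15 syn, by analogy with 6α,12-germacranolides, which gives the trans (1R,10R) epoxide.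

**Compound list**

1 | (R)-2,2-dimethyl-1,3-dioxolane-4-carbaldehyde | O=C[C@H]1COC(C)(C)O1 | starting material
2 | 2-(triphenyl-λ5-phosphanylidene)propanal | CC(C=O)=P(c1ccccc1)(c1ccccc1)c1ccccc1 | starting material
3 | (S,E)-3-(2,2-dimethyl-1,3-dioxolan-4-yl)-2-methylprop-2-enal | O=C/C(C)=C/[C@H]1COC(C)(C)O1 | intermediate
4 | methyl (E)-2-methylbut-2-enoate | C/C=C(\C)C(=O)OC | starting material
5 | tert-butyl[(1-methoxy-2-methylbuta-1,3-dien-1-yl)oxy]dimethylsilane (ketene acetal geometry not defined, not transferred) | C=CC(C)=C(OC)O[Si](C)(C)C(C)(C)C | intermediate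
6 | methyl (2E,5S,6E)-7-[(4S)-2,2-dimethyl-1,3-dioxolan-4-yl]-5-hydroxy-2,6-dimethylhepta-2,6-dienoate | COC(=O)/C(C)=C/C[C@H](O)/C(C)=C/[C@H]1COC(C)(C)O1 | intermediate
7 | (2E,5S,6E)-7-[(4S)-2,2-dimethyl-1,3-dioxolan-4-yl]-2,6-dimethylhepta-2,6-diene-1,5-diol | OC/C(C)=C/C[C@H](O)/C(C)=C/[C@H]1COC(C)(C)O1 | intermediate
8 | (1E,3S,5E)-7-chloro-1-[(4S)-2,2-dimethyl-1,3-dioxolan-4-yl]-2,6-dimethylhepta-1,5-dien-3-ol | ClC/C(C)=C/C[C@H](O)/C(C)=C/[C@H]1COC(C)(C)O1 | intermediate
9 | (1E,3S,5E)-7-chloro-1-[(4S)-2,2-dimethyl-1,3-dioxolan-4-yl]-2,6-dimethylhepta-1,5-dien-3-yl acetate | ClC/C(C)=C/C[C@H](OC(C)=O)/C(C)=C/[C@H]1COC(C)(C)O1 | intermediate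
10 | (2S,3E,5S,7E)-9-chloro-1,2-dihydroxy-4,8-dimethylnona-3,7-dien-5-yl acetate | ClC/C(C)=C/C[C@H](OC(C)=O)/C(C)=C/[C@H](O)CO | intermediate
11 | (2S,3E,5S,7E)-9-chloro-4,8-dimethyl-1,2-bis(triethylsilyloxy)nona-3,7-dien-5-yl acetate | ClC/C(C)=C/C[C@H](OC(C)=O)/C(C)=C/[C@H](O[Si](CC)(CC)CC)CO[Si](CC)(CC)CC | intermediate
12 | (2S,3E,5S,7E)-9-chloro-4,8-dimethyl-1-oxo-2-(triethylsilyloxy)nona-3,7-dien-5-yl acetate | ClC/C(C)=C/C[C@H](OC(C)=O)/C(C)=C/[C@H](O[Si](CC)(CC)CC)C=O | intermediate
13 | allyl acetate | CC(=O)OCC=C | starting material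
14 | allyl (4S,5E,7S,9E)-7-acetoxy-11-chloro-3-hydroxy-6,10-dimethyl-4-(triethylsilyloxy)undeca-5,9-dienoate (C3 epimers) | ClC/C(C)=C/C[C@H](OC(C)=O)/C(C)=C/[C@H](O[Si](CC)(CC)CC)C(O)CC(=O)OCC=C | intermediate
15 | allyl (4S,5E,7S,9E)-7-acetoxy-11-chloro-6,10-dimethyl-3-oxo-4-(triethylsilyloxy)undeca-5,9-dienoate | ClC/C(C)=C/C[C@H](OC(C)=O)/C(C)=C/[C@H](O[Si](CC)(CC)CC)C(=O)CC(=O)OCC=C | intermediate
16 | allyl (3S,4E,6S,8E)-6-acetoxy-5,9-dimethyl-2-oxo-3-(triethylsilyloxy)cyclodeca-4,8-diene-1-carboxylate (C1 epimers) | C=CCOC(=O)C1C/C(C)=C/C[C@H](OC(C)=O)/C(C)=C/[C@H](O[Si](CC)(CC)CC)C1=O | intermediate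
17 | (3S,4E,6S,8E)-6-acetoxy-5,9-dimethyl-2-oxo-3-(triethylsilyloxy)cyclodeca-4,8-diene-1-carboxylic acid (C1 epimers) | OC(=O)C1C/C(C)=C/C[C@H](OC(C)=O)/C(C)=C/[C@H](O[Si](CC)(CC)CC)C1=O | intermediate
18 | (2S,3E,5S,7E)-5-acetoxy-4,8-dimethyl-2-(triethylsilyloxy)cyclodeca-3,7-dien-1-one (germacrane C6 S, C3 S) | O=C1CC/C(C)=C/C[C@H](OC(C)=O)/C(C)=C/[C@@H]1O[Si](CC)(CC)CC | intermediate
19 | (2S,3E,5S,7E)-5-acetoxy-2-hydroxy-4,8-dimethylcyclodeca-3,7-dien-1-one | O=C1CC/C(C)=C/C[C@H](OC(C)=O)/C(C)=C/[C@@H]1O | intermediate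
20 | (2S,3E,5S,7E)-5-acetoxy-4,8-dimethyl-2-(methylsulfonyloxy)cyclodeca-3,7-dien-1-one | O=C1CC/C(C)=C/C[C@H](OC(C)=O)/C(C)=C/[C@@H]1OS(C)(=O)=O | intermediate
21 | tert-butyl 2-(diethoxyphosphoryl)acetate | CCOP(=O)(OCC)CC(=O)OC(C)(C)C | starting material
22 | tert-butyl 2-(diethoxyphosphoryl)-3-(dimethylamino)propanoate | CCOP(=O)(OCC)C(CN(C)C)C(=O)OC(C)(C)C | intermediate
23 | [3-tert-butoxy-2-(diethoxyphosphoryl)-3-oxopropyl]trimethylammonium iodide | CCOP(=O)(OCC)C(C[N+](C)(C)C)C(=O)OC(C)(C)C.[I-] | intermediate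
24 | tert-butyl 2-(diethoxyphosphoryl)prop-2-enoate | C=C(C(=O)OC(C)(C)C)P(=O)(OCC)OCC | intermediate
25 | 2-(diethoxyphosphoryl)prop-2-enoic acid | C=C(C(=O)O)P(=O)(OCC)OCC | intermediate
26 | caesium acetate | [Cs+].CC(=O)[O-] | starting material
27 | (1R,2E,4S,6E)-4-acetoxy-3,7-dimethyl-10-oxocyclodeca-2,6-dien-1-yl 2-(diethoxyphosphoryl)prop-2-enoate | O=C1CC/C(C)=C/C[C@H](OC(C)=O)/C(C)=C/[C@H]1OC(=O)C(=C)P(=O)(OCC)OCC | intermediate
28 | caesium carbanide of (1R,2E,4S,6E)-4-acetoxy-3,7-dimethyl-10-oxocyclodeca-2,6-dien-1-yl 3-acetoxy-2-(diethoxyphosphoryl)propanoate | [Cs+].O=C1CC/C(C)=C/C[C@H](OC(C)=O)/C(C)=C/[C@H]1OC(=O)[C-](COC(C)=O)P(=O)(OCC)OCC | intermediate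
29 | (3S,6R)-3,13-diacetoxygermacra-1(10)E,4E,7(11)-trien-12,6-olide | CC(=O)OCC1=C2CC/C(C)=C/C[C@H](OC(C)=O)/C(C)=C/[C@H]2OC1=O | intermediate
30 | (1R,3S,6R,10R)-3,13-diacetoxy-1,10-epoxygermacra-4E,7(11)-dien-12,6-olide | CC(=O)OCC1=C2CC[C@@]3(C)O[C@@H]3C[C@H](OC(C)=O)/C(C)=C/[C@H]2OC1=O | target

**Step count and risks**

Total step count: 19. Longest linear sequence: 16 steps (steps 1, 3–15, 18 and 19).

Steps most likely to fail:

1. Step 18 (proposed new method). The conjugate addition of acetate may be too slow or too reversible to feed the olefination, so that oligomerisation of the phosphonoacrylate or enolisation and epimerisation at C6 takes over. Fallback with known chemistry, from mesylate 20 back to 29: the displacement with the caesium salt of 25 is kept (ester 27 in the flask), but the third component becomes an alkoxide, for which the tandem conjugate addition–HWE is an established reaction type. Sodium 4-methoxybenzyl oxide (NaH, 4-methoxybenzyl alcohol, THF, −40 °C → rt) should give (3S,6R)-3-acetoxy-13-(4-methoxybenzyloxy)germacra-1(10)E,4E,7(11)-trien-12,6-olide F1. DDQ in CH2Cl2/pH 7 buffer then unmasks (3S,6R)-3-acetoxy-13-hydroxygermacra-1(10)E,4E,7(11)-trien-12,6-olide F2, and Ac2O/pyridine acetylates the primary alcohol to rejoin the route at 29.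

2. Step 12. Intermolecular alkylation (oligomerisation) or O-alkylation may outrun the strained ten-membered C-alkylation. Fallback, from aldehyde 12 back to ketone 18, changes the nucleophile class and the traceless group to a sulfone. Addition of LiCH2SO2Ph (methyl phenyl sulfone, n-BuLi, THF, −78 °C) gives (3S,4E,6S,8E)-10-chloro-2-hydroxy-5,9-dimethyl-1-(phenylsulfonyl)-3-(triethylsilyloxy)deca-4,8-dien-6-yl acetate F3. Dess–Martin oxidation gives (3S,4E,6S,8E)-10-chloro-5,9-dimethyl-2-oxo-1-(phenylsulfonyl)-3-(triethylsilyloxy)deca-4,8-dien-6-yl acetate F4. Cs2CO3 at high dilution closes the ring through the softer, more acidic sulfonyl-stabilised carbanion to (2S,3E,5S,7E)-5-acetoxy-4,8-dimethyl-10-(phenylsulfonyl)-2-(triethylsilyloxy)cyclodeca-3,7-dien-1-one F5. Reductive desulfonylation with Al(Hg) in wet THF rejoins the route at 18.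

3. Step 3. Facial selectivity at C3 may be poor, or the acetonide may be lost under the silicon Lewis acid. Fallback, from enal 3 (with dienolate 5) back to 6, sets C3 by reduction instead of by the C–C bond formation. An achiral vinylogous Mukaiyama aldol (BF3·OEt2, CH2Cl2, −78 °C) gives methyl (2E,5RS,6E)-7-[(4S)-2,2-dimethyl-1,3-dioxolan-4-yl]-5-hydroxy-2,6-dimethylhepta-2,6-dienoate F6 as the C5 epimer mixture. MnO2 oxidises the allylic alcohol to methyl (2E,6E)-7-[(4S)-2,2-dimethyl-1,3-dioxolan-4-yl]-2,6-dimethyl-5-oxohepta-2,6-dienoate F7. CBS reduction with (R)-2-methyl-CBS-oxazaborolidine and catecholborane at −78 °C should return the (5S)-alcohol 6 under reagent control.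

**Further compounds**

F1 | step 18 | (3S,6R)-3-acetoxy-13-(4-methoxybenzyloxy)germacra-1(10)E,4E,7(11)-trien-12,6-olide | COc1ccc(COCC2=C3CC/C(C)=C/C[C@H](OC(C)=O)/C(C)=C/[C@H]3OC2=O)cc1
F2 | step 18 | (3S,6R)-3-acetoxy-13-hydroxygermacra-1(10)E,4E,7(11)-trien-12,6-olide | OCC1=C2CC/C(C)=C/C[C@H](OC(C)=O)/C(C)=C/[C@H]2OC1=O
F3 | step 12 | (3S,4E,6S,8E)-10-chloro-2-hydroxy-5,9-dimethyl-1-(phenylsulfonyl)-3-(triethylsilyloxy)deca-4,8-dien-6-yl acetate (C2 epimers) | ClC/C(C)=C/C[C@H](OC(C)=O)/C(C)=C/[C@H](O[Si](CC)(CC)CC)C(O)CS(=O)(=O)c1ccccc1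
F4 | step 12 | (3S,4E,6S,8E)-10-chloro-5,9-dimethyl-2-oxo-1-(phenylsulfonyl)-3-(triethylsilyloxy)deca-4,8-dien-6-yl acetate | ClC/C(C)=C/C[C@H](OC(C)=O)/C(C)=C/[C@H](O[Si](CC)(CC)CC)C(=O)CS(=O)(=O)c1ccccc1
F5 | step 12 | (2S,3E,5S,7E)-5-acetoxy-4,8-dimethyl-10-(phenylsulfonyl)-2-(triethylsilyloxy)cyclodeca-3,7-dien-1-one (C10 epimers) | O=C1C(S(=O)(=O)c2ccccc2)C/C(C)=C/C[C@H](OC(C)=O)/C(C)=C/[C@@H]1O[Si](CC)(CC)CC
F6 | step 3 | methyl (2E,5RS,6E)-7-[(4S)-2,2-dimethyl-1,3-dioxolan-4-yl]-5-hydroxy-2,6-dimethylhepta-2,6-dienoate | COC(=O)/C(C)=C/CC(O)/C(C)=C/[C@H]1COC(C)(C)O1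
F7 | step 3 | methyl (2E,6E)-7-[(4S)-2,2-dimethyl-1,3-dioxolan-4-yl]-2,6-dimethyl-5-oxohepta-2,6-dienoate | COC(=O)/C(C)=C/CC(=O)/C(C)=C/[C@H]1COC(C)(C)O1
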